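The ε ring is a cyclohexene in which the C4'=C5' double bond lies between the oxygen-bearing C3' and C6', which carries C7': a 1,4-relationship across an alkene, the signature of a 2-pyranone Diels–Alder adduct. Everything therefore rests on the [4+2] union of 4-methyl-2H-pyran-2-one (C3'–C7' plus the C5' methyl) with isobutene (C1', C2' and the geminal methyls). One operation forms C1'–C6' and C2'–C3', closes the carbocycle and sets both ring stereocentres, while the surviving lactone bridge keeps O3' and C7' on the same face. Lactol opening, Mitsunobu inversion with palmitic acid and a C15 + C10 + C15 Wittig assembly with a myristoylated β half made from (4R,6R)-actinol finish the target.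

Key step: step 3

Remark: positions in the target are given in carotenoid numbering (primed for the ε half); (4R,6R)-4-hydroxy-2,2,6-trimethylcyclohexanone (actinol) and (2E,4E,6E)-2,7-dimethylocta-2,4,6-trienedial are taken as purchased building blocks.
Remark: the pyranone carries no extra activating or chelating substituent, because C3, C5 and C6 of the diene all end as CH positions (bridgehead or vinylic) from which such a group could not be removed cleanly; activation and face selection are left to the catalyst.
Remark: the sense of induction in step 3 is to be found by trial; the catalyst enantiomer that favours the required face is meant.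

**ε half (steps 1–8)**

Step 1
Reactants: 1 ethyl 3-methylbut-2-enoate
Product: 2 ethyl (4E)-5-(dimethylamino)-3-methylpenta-2,4-dienoate (2E/2Z mixture)
Conditions: t-BuOCH(NMe2)2 (1.5 equiv), neat, 110 °C
Reagents that add atoms: tert-butoxybis(dimethylamino)methane, CN(C)C(OC(C)(C)C)N(C)C
Why: Aminomethylenation of an activated methyl group with an aminal ester, in which the reagent ionises to a formamidinium tert-butoxide pair, the alkoxide removes a γ-proton of the vinylogous ester and the dienolate condenses at the γ-carbon, loss of dimethylamine giving the conjugated push–pull dienamine as the thermodynamic product.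

Step 2
Reactants: 2 ethyl (4E)-5-(dimethylamino)-3-methylpenta-2,4-dienoate
Product: 3 4-methyl-2H-pyran-2-one
Conditions: AcOH–2 M aq. H2SO4 (3:1) as medium, 90 °C
Reagents that add atoms: water, O
Why: Acid hydrolysis of the enamine to the 5-hydroxydienoate, easy E/Z equilibration of the push–pull C2=C3 bond and lactonisation with loss of ethanol give the 2-pyranone (enaminoester-to-pyranone cyclisation).

Step 3
Reactants: 3 4-methyl-2H-pyran-2-one; 4 isobutene
Product: 5 (1S,4R)-5,8,8-trimethyl-2-oxabicyclo[2.2.2]oct-5-en-3-one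
Conditions: 4 (10 equiv), 1-(2-methylphenyl)-3,3-diphenyltetrahydro-1H,3H-pyrrolo[1,2-c][1,3,2]oxazaborole (22 mol%, enantiomer chosen for (1S,4R)-5)/AlBr3 (20 mol%), 2,6-di-tert-butyl-4-methylpyridine (5 mol%), CH2Cl2, −78 → −30 °C, sealed vessel
Reagents that add atoms: none
Why: Proposed new method: the cationic boron Lewis acid binds the pyranone carbonyl at the lone pair syn to C3–H (the α-C–H···O contact typical of this catalyst class), turning the diene into a 2-boryloxypyrylium-like species that is most electrophilic at C6, so the CH2 terminus of isobutene bonds there first while the incipient tertiary cation is captured by C3 of the developing dienolate in one concerted, asynchronous, suprafacial [4+2] event. The closest known reaction type is the inverse-electron-demand Diels–Alder reaction of 2-pyranones with alkenes under heat, high pressure or achiral Lewis acids, which gives isolable 2-oxabicyclo[2.2.2]octenones, combined with oxazaborolidinium-catalysed enantioselective Diels–Alder reactions of carbonyl-activated π systems. The six-membered carbocycle is closed by intermolecular cycloaddition across C3 and C6 of the pyranone (new bonds C4–C8 and C1–C7 of 5), the lactone bridge being carried over unchanged. The two new stereocentres C1 and C4 are created together and their relative configuration is dictated by the bridge, so only the pyranone face has to be chosen, which the catalyst does by covering one face with its aryl groups. Regioselectivity follows from the matched polarity of both partners, no endo/exo question arises because the dienophile has two identical substituents on one carbon and none on the other, and the remaining demand, cycloaddition rather than ene reaction or cationic oligomerisation of isobutene, is addressed by the proton-free Lewis acid, the hindered pyridine as proton trap and the low temperature. Turnover is expected because the pyranone carbonyl is more basic than that of the saturated lactone product, and at −30 °C the adduct is far below the temperature of retro-[4+2] loss of CO2.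

Step 4
Reactants: 5 (1S,4R)-5,8,8-trimethyl-2-oxabicyclo[2.2.2]oct-5-en-3-one
Product: 6 (1S,4R)-5,8,8-trimethyl-2-oxabicyclo[2.2.2]oct-5-en-3-ol (lactol; both C3 epimers; used crude)
Conditions: i-Bu2AlH (1.1 equiv), CH2Cl2, −78 °C; Rochelle salt work-up
Reagents that add atoms: none
Why: Partial reduction of a lactone to the lactol with one equivalent of i-Bu2AlH at −78 °C, where the tetrahedral aluminium hemiacetal persists until work-up; neither bridgehead is affected and the new hemiacetal centre is inconsequential.

Step 5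
Reactants: 6 (1S,4R)-5,8,8-trimethyl-2-oxabicyclo[2.2.2]oct-5-en-3-ol
Product: 8 (3S,6R)-3-hydroxy-α-ionone [(3E)-4-((1R,4S)-4-hydroxy-2,6,6-trimethylcyclohex-2-en-1-yl)but-3-en-2-one], via hydroxy aldehyde 7 (not isolated)
Conditions: Ph3P=CHC(O)CH3 (2 equiv), PhCO2H (10 mol%), toluene, 80 °C
Reagents that add atoms: 1-(triphenyl-λ5-phosphanylidene)propan-2-one, CC(=O)C=P(c1ccccc1)(c1ccccc1)c1ccccc1
Why: Wittig olefination of a lactol through its ring-opened aldehyde tautomer 7 with a stabilised, essentially non-basic ylide, which gives the E-enone and should leave the C6' hydrogen (α to the aldehyde and allylic) and the cis O3'/C7' relationship untouched.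

Step 6
Reactants: 8 (3S,6R)-3-hydroxy-α-ionone; 9 palmitic acid
Product: 10 (1R,4R)-3,5,5-trimethyl-4-[(1E)-3-oxobut-1-en-1-yl]cyclohex-2-en-1-yl hexadecanoate [(3R,6R)-3-palmitoyloxy-α-ionone]
Conditions: 9 (1.3 equiv), PPh3 (1.5 equiv), DIAD (1.5 equiv), THF, 0 °C → rt
Reagents that add atoms: none
Why: Mitsunobu esterification, in which palmitate displaces the alkoxyphosphonium leaving group in SN2 fashion and inverts C3' from S to R to give the trans (3'R,6'R) ester, the SN2' alternative being disfavoured because it would have to occur at the fully substituted C5'.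

Step 7
Reactants: 10 (3R,6R)-3-palmitoyloxy-α-ionone
Product: 11 (1R,4R)-4-[(1E)-3-hydroxy-3-methylpenta-1,4-dien-1-yl]-3,5,5-trimethylcyclohex-2-en-1-yl hexadecanoate (both carbinol epimers)
Conditions: CH2=CHMgBr (1.2 equiv), THF, −78 °C; pH 7 buffer
Reagents that add atoms: vinylmagnesium bromide, C=C[Mg]Br
Why: Grignard 1,2-addition to the methyl ketone, which at −78 °C is much faster than attack on the ester of a secondary alcohol; the new carbinol centre is formed without control and is erased in step 8.

Step 8
Reactants: 11 (1R,4R)-4-[(1E)-3-hydroxy-3-methylpenta-1,4-dien-1-yl]-3,5,5-trimethylcyclohex-2-en-1-yl hexadecanoate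
Product: 12 {(2E,4E)-5-[(1R,4R)-4-(hexadecanoyloxy)-2,6,6-trimethylcyclohex-2-en-1-yl]-3-methylpenta-2,4-dien-1-yl}triphenylphosphonium bromide
Conditions: Ph3P·HBr (1.05 equiv), CH2Cl2, 0 °C → rt; crystallisation
Reagents that add atoms: triphenylphosphine hydrobromide, Br.c1ccccc1P(c1ccccc1)c1ccccc1
Why: Classical conversion of a vinyl carbinol into a carotenoid Wittig salt: acid ionises the tertiary bis-allylic alcohol to a pentadienyl cation that PPh3 captures at the unhindered terminus (allylic transposition), the (2E,4E) salt being purified by crystallisation, while the less ionisable secondary allylic ester and C3'/C6' are not touched.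

**β half (steps 9–14)**

Step 9
Reactants: 13 (4R,6R)-4-hydroxy-2,2,6-trimethylcyclohexanone; 14 myristic acid
Product: 15 (1R,5R)-3,3,5-trimethyl-4-oxocyclohexyl tetradecanoate
Conditions: 14 (1.1 equiv), DCC (1.2 equiv), DMAP (10 mol%), CH2Cl2, rt
Reagents that add atoms: none
Why: Steglich esterification of the secondary alcohol with retention at the carbinol carbon; the hindered ketone is inert.

Step 10
Reactants: 15 (1R,5R)-3,3,5-trimethyl-4-oxocyclohexyl tetradecanoate
Product: 16 (1R)-3,5,5-trimethyl-4-{[(trifluoromethyl)sulfonyl]oxy}cyclohex-3-en-1-yl tetradecanoate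
Conditions: Tf2O (1.3 equiv), 2,6-di-tert-butyl-4-methylpyridine (1.5 equiv), CH2Cl2, 0 °C → rt
Reagents that add atoms: trifluoromethanesulfonic anhydride, O=S(=O)(OS(=O)(=O)C(F)(F)F)C(F)(F)F
Why: Enol triflate formation by O-triflylation of the ketone and loss of the only α-proton (the other α-carbon is quaternary) under buffered, non-nucleophilic conditions that an ester tolerates, giving a single tetrasubstituted enol triflate and deliberately erasing the methyl-bearing stereocentre while the future C3 is unaffected.

Step 11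
Reactants: 16 (1R)-3,5,5-trimethyl-4-{[(trifluoromethyl)sulfonyl]oxy}cyclohex-3-en-1-yl tetradecanoate
Product: 17 (1R)-3,5,5-trimethyl-4-[(1E)-3-oxobut-1-en-1-yl]cyclohex-3-en-1-yl tetradecanoate [(3R)-3-myristoyloxy-β-ionone]
Conditions: CH2=CHC(O)CH3 (3 equiv), Pd(OAc)2 (5 mol%), PPh3 (10 mol%), Et3N (2 equiv), DMF, 70 °C
Reagents that add atoms: methyl vinyl ketone, CC(=O)C=C
Why: Heck reaction of an alkenyl triflate with an electron-poor alkene (oxidative addition to zerovalent palladium formed in situ, carbopalladation, syn β-hydride elimination), which gives the E-dienone of the β-ionone skeleton without involving the homoallylic ester stereocentre.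

Step 12
Reactants: 17 (3R)-3-myristoyloxy-β-ionone
Product: 18 (1R)-4-[(1E)-3-hydroxy-3-methylpenta-1,4-dien-1-yl]-3,5,5-trimethylcyclohex-3-en-1-yl tetradecanoate (both carbinol epimers)
Conditions: CH2=CHMgBr (1.2 equiv), THF, −78 °C; pH 7 buffer
Reagents that add atoms: vinylmagnesium bromide, C=C[Mg]Br
Why: Ketone-selective Grignard 1,2-addition at −78 °C as in step 7; the uncontrolled carbinol centre disappears in step 13.

Step 13
Reactants: 18 (1R)-4-[(1E)-3-hydroxy-3-methylpenta-1,4-dien-1-yl]-3,5,5-trimethylcyclohex-3-en-1-yl tetradecanoate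
Product: 19 {(2E,4E)-3-methyl-5-[(4R)-2,6,6-trimethyl-4-(tetradecanoyloxy)cyclohex-1-en-1-yl]penta-2,4-dien-1-yl}triphenylphosphonium bromide
Conditions: Ph3P·HBr (1.05 equiv), CH2Cl2, 0 °C → rt; crystallisation
Reagents that add atoms: triphenylphosphine hydrobromide, Br.c1ccccc1P(c1ccccc1)c1ccccc1
Why: The same ionisation and terminal capture by PPh3 as in step 8, here on the β-ionone series for which this vinyl carbinol route to the C15 Wittig salt is long established; the non-allylic C3 ester is inert.

Step 14
Reactants: 19 β-C15 phosphonium bromide; 20 (2E,4E,6E)-2,7-dimethylocta-2,4,6-trienedial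
Product: 22 (1R)-3,5,5-trimethyl-4-[(1E,3E,5E,7E,9E,11E)-3,7,12-trimethyl-13-oxotrideca-1,3,5,7,9,11-hexaen-1-yl]cyclohex-3-en-1-yl tetradecanoate [(3R)-3-myristoyloxy-12'-apo-β-caroten-12'-al], via β-C15 phosphorane 21 (not isolated)
Conditions: 20 (2.5 equiv), 1,2-epoxybutane, reflux; then heptane, 80 °C (Z → E), crystallisation; excess 20 recovered
Reagents that add atoms: none
Why: Wittig reaction in which the ylide 21 is generated under neutral conditions by bromide opening of the epoxide (the resulting bromoalkoxide is the base), so the ester survives; the excess of the symmetrical dialdehyde favours mono-olefination and heating equilibrates the C11=C12 Z isomer to E.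

**Union**

Step 15
Reactants: 12 ε-C15 phosphonium bromide; 22 (3R)-3-myristoyloxy-12'-apo-β-caroten-12'-al
Product: 24 (3R,3'R,6'R)-3-(tetradecanoyloxy)-β,ε-caroten-3'-yl hexadecanoate (lutein 3-myristate 3'-palmitate, CNP0230054.1), via ε-C15 phosphorane 23 (not isolated)
Conditions: 12 (1.2 equiv), 1,2-epoxybutane, reflux, Ar, dark; then heptane, 90 °C (Z → E); chromatography and crystallisation
Reagents that add atoms: none
Why: Second epoxide-mediated Wittig reaction, forming C11'=C12' under conditions that spare both esters and all three stereocentres; the Z isomer of the new bond is converted to the all-E compound by the thermal isomerisation usual for carotenoids.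

**Compound list**

1 | ethyl 3-methylbut-2-enoate | CCOC(=O)C=C(C)C | starting material
2 | ethyl (4E)-5-(dimethylamino)-3-methylpenta-2,4-dienoate (2E/2Z mixture) | CCOC(=O)C=C(C)/C=C/N(C)C | intermediate
3 | 4-methyl-2H-pyran-2-one | CC1=CC(=O)OC=C1 | intermediate
4 | isobutene (2-methylprop-1-ene) | CC(C)=C | starting material
5 | (1S,4R)-5,8,8-trimethyl-2-oxabicyclo[2.2.2]oct-5-en-3-one | O=C2O[C@@H]1C=C(C)[C@H]2C(C)(C)C1 | intermediate
6 | (1S,4R)-5,8,8-trimethyl-2-oxabicyclo[2.2.2]oct-5-en-3-ol (both C3 epimers) | OC2O[C@@H]1C=C(C)[C@H]2C(C)(C)C1 | intermediate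
7 | (1R,4S)-4-hydroxy-2,6,6-trimethylcyclohex-2-ene-1-carbaldehyde | O[C@@H]1C=C(C)[C@H](C=O)C(C)(C)C1 | intermediate
8 | (3S,6R)-3-hydroxy-α-ionone; (3E)-4-[(1R,4S)-4-hydroxy-2,6,6-trimethylcyclohex-2-en-1-yl]but-3-en-2-one | O[C@@H]1C=C(C)[C@H](/C=C/C(C)=O)C(C)(C)C1 | intermediate
9 | palmitic acid | CCCCCCCCCCCCCCCC(=O)O | starting material
10 | (1R,4R)-3,5,5-trimethyl-4-[(1E)-3-oxobut-1-en-1-yl]cyclohex-2-en-1-yl hexadecanoate | CCCCCCCCCCCCCCCC(=O)O[C@H]1C=C(C)[C@H](/C=C/C(C)=O)C(C)(C)C1 | intermediate
11 | (1R,4R)-4-[(1E)-3-hydroxy-3-methylpenta-1,4-dien-1-yl]-3,5,5-trimethylcyclohex-2-en-1-yl hexadecanoate (carbinol epimers) | CCCCCCCCCCCCCCCC(=O)O[C@H]1C=C(C)[C@H](/C=C/C(C)(O)C=C)C(C)(C)C1 | intermediate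
12 | {(2E,4E)-5-[(1R,4R)-4-(hexadecanoyloxy)-2,6,6-trimethylcyclohex-2-en-1-yl]-3-methylpenta-2,4-dien-1-yl}triphenylphosphonium bromide | CCCCCCCCCCCCCCCC(=O)O[C@H]1C=C(C)[C@H](/C=C/C(C)=C/C[P+](c2ccccc2)(c2ccccc2)c2ccccc2)C(C)(C)C1.[Br-] | intermediate
13 | (4R,6R)-4-hydroxy-2,2,6-trimethylcyclohexanone (actinol) | O=C1[C@H](C)C[C@@H](O)CC1(C)C | starting material
14 | myristic acid | CCCCCCCCCCCCCC(=O)O | starting material
15 | (1R,5R)-3,3,5-trimethyl-4-oxocyclohexyl tetradecanoate | O=C1[C@H](C)C[C@@H](OC(=O)CCCCCCCCCCCCC)CC1(C)C | intermediate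
16 | (1R)-3,5,5-trimethyl-4-{[(trifluoromethyl)sulfonyl]oxy}cyclohex-3-en-1-yl tetradecanoate | FC(F)(F)S(=O)(=O)OC1=C(C)C[C@@H](OC(=O)CCCCCCCCCCCCC)CC1(C)C | intermediate
17 | (1R)-3,5,5-trimethyl-4-[(1E)-3-oxobut-1-en-1-yl]cyclohex-3-en-1-yl tetradecanoate | CC(=O)/C=C/C1=C(C)C[C@@H](OC(=O)CCCCCCCCCCCCC)CC1(C)C | intermediate
18 | (1R)-4-[(1E)-3-hydroxy-3-methylpenta-1,4-dien-1-yl]-3,5,5-trimethylcyclohex-3-en-1-yl tetradecanoate (carbinol epimers) | C=CC(C)(O)/C=C/C1=C(C)C[C@@H](OC(=O)CCCCCCCCCCCCC)CC1(C)C | intermediate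
19 | {(2E,4E)-3-methyl-5-[(4R)-2,6,6-trimethyl-4-(tetradecanoyloxy)cyclohex-1-en-1-yl]penta-2,4-dien-1-yl}triphenylphosphonium bromide | [Br-].c1ccccc1[P+](c1ccccc1)(c1ccccc1)C/C=C(C)/C=C/C2=C(C)C[C@@H](OC(=O)CCCCCCCCCCCCC)CC2(C)C | intermediate
20 | (2E,4E,6E)-2,7-dimethylocta-2,4,6-trienedial | O=C/C(C)=C/C=C/C=C(C)/C=O | starting material
21 | ylide of 19; (1R)-3,5,5-trimethyl-4-[(1E,3E)-3-methyl-5-(triphenyl-λ5-phosphanylidene)penta-1,3-dien-1-yl]cyclohex-3-en-1-yl tetradecanoate | c1ccccc1P(c1ccccc1)(c1ccccc1)=C/C=C(C)/C=C/C2=C(C)C[C@@H](OC(=O)CCCCCCCCCCCCC)CC2(C)C | intermediate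
22 | (1R)-3,5,5-trimethyl-4-[(1E,3E,5E,7E,9E,11E)-3,7,12-trimethyl-13-oxotrideca-1,3,5,7,9,11-hexaen-1-yl]cyclohex-3-en-1-yl tetradecanoate | O=C/C(C)=C/C=C/C=C(C)/C=C/C=C(C)/C=C/C2=C(C)C[C@@H](OC(=O)CCCCCCCCCCCCC)CC2(C)C | intermediate
23 | ylide of 12; (1R,4R)-3,5,5-trimethyl-4-[(1E,3E)-3-methyl-5-(triphenyl-λ5-phosphanylidene)penta-1,3-dien-1-yl]cyclohex-2-en-1-yl hexadecanoate | CCCCCCCCCCCCCCCC(=O)O[C@H]1C=C(C)[C@H](/C=C/C(C)=C/C=P(c2ccccc2)(c2ccccc2)c2ccccc2)C(C)(C)C1 | intermediate
24 | (3R,3'R,6'R)-3-(tetradecanoyloxy)-β,ε-caroten-3'-yl hexadecanoate (all-E) | CCCCCCCCCCCCCCCC(=O)O[C@H]1C=C(C)[C@H](/C=C/C(C)=C/C=C/C(C)=C/C=C/C=C(C)/C=C/C=C(C)/C=C/C2=C(C)C[C@@H](OC(=O)CCCCCCCCCCCCC)CC2(C)C)C(C)(C)C1 | target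

**Step count and risks**

Total step count: 15 (ε half: steps 1–8; β half: steps 9–14; union: step 15).
Longest linear sequence: 9 steps (steps 1–8 and 15).

Steps most likely to fail:

1. Step 3. The Lewis-acid cycloaddition may not turn over, isobutene may oligomerise by a cationic chain, the polarised transition state may leak to an ene-type adduct at C6, or the catalyst may discriminate the two pyranone faces poorly. The fallback uses known chemistry and sets out from 3 and 4: the uncatalysed cycloaddition under high pressure (about 1.2 GPa, CH2Cl2, 50 °C), the established way of obtaining bridged lactones from 2-pyranones and alkenes without loss of CO2, should give the racemate, that is 5 together with its antipode (1R,4S)-5,8,8-trimethyl-2-oxabicyclo[2.2.2]oct-5-en-3-one F1. Preparative chromatography on a chiral stationary phase (cellulose tris(3,5-dimethylphenylcarbamate), supercritical CO2/MeOH) separates the two, and the route is rejoined at 5.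

2. Step 5. In the warm olefination the ring-opened β,γ-unsaturated aldehyde may epimerise at C6', its C4'=C5' bond may move into conjugation, or the lactol may open incompletely. The fallback sets out from 5 and avoids both the lactol and heating. Aminolysis with MeNH(OMe)·HCl/Me3Al (CH2Cl2, 0 °C → rt) gives (1R,4S)-4-hydroxy-N-methoxy-N,2,6,6-tetramethylcyclohex-2-ene-1-carboxamide F2. Silylation (Et3SiCl, imidazole, DMF) gives (1R,4S)-N-methoxy-N,2,6,6-tetramethyl-4-[(triethylsilyl)oxy]cyclohex-2-ene-1-carboxamide F3. Reduction with i-Bu2AlH (THF, −78 °C) gives (1R,4S)-2,6,6-trimethyl-4-[(triethylsilyl)oxy]cyclohex-2-ene-1-carbaldehyde F4. Horner–Wadsworth–Emmons olefination at room temperature with dimethyl (2-oxopropyl)phosphonate, LiCl and i-Pr2NEt in MeCN gives (3E)-4-{(1R,4S)-2,6,6-trimethyl-4-[(triethylsilyl)oxy]cyclohex-2-en-1-yl}but-3-en-2-one F5. Desilylation (AcOH–THF–H2O, rt) returns the route to 8.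

3. Step 6. The allylic alkoxyphosphonium ion may ionise, so that stereochemical fidelity at C3' is lost through SN1 or SN2' leakage, or it may eliminate to a cyclohexadiene. The fallback sets out from 8 and makes the ionisation deliberate. Dilute aqueous acid (0.1 M HCl, THF–H2O, rt), the known way of interconverting the C3' epimers of hydroxylated ε end groups, should equilibrate 8 with its C3' epimer (3R,6R)-3-hydroxy-α-ionone F6. The two diastereomers are separated on silica, 8 is recycled, and F6 is esterified with 9 under Steglich conditions (DCC, DMAP, CH2Cl2; retention), which comes back to the route at 10.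

Further compounds
F1 | step 3 | (1R,4S)-5,8,8-trimethyl-2-oxabicyclo[2.2.2]oct-5-en-3-one | O=C2O[C@H]1C=C(C)[C@@H]2C(C)(C)C1
F2 | step 5 | (1R,4S)-4-hydroxy-N-methoxy-N,2,6,6-tetramethylcyclohex-2-ene-1-carboxamide | O[C@@H]1C=C(C)[C@H](C(=O)N(C)OC)C(C)(C)C1
F3 | step 5 | (1R,4S)-N-methoxy-N,2,6,6-tetramethyl-4-[(triethylsilyl)oxy]cyclohex-2-ene-1-carboxamide | CC[Si](CC)(CC)O[C@@H]1C=C(C)[C@H](C(=O)N(C)OC)C(C)(C)C1
F4 | step 5 | (1R,4S)-2,6,6-trimethyl-4-[(triethylsilyl)oxy]cyclohex-2-ene-1-carbaldehyde | CC[Si](CC)(CC)O[C@@H]1C=C(C)[C@H](C=O)C(C)(C)C1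
F5 | step 5 | (3E)-4-{(1R,4S)-2,6,6-trimethyl-4-[(triethylsilyl)oxy]cyclohex-2-en-1-yl}but-3-en-2-one | CC[Si](CC)(CC)O[C@@H]1C=C(C)[C@H](/C=C/C(C)=O)C(C)(C)C1
F6 | step 6 | (3R,6R)-3-hydroxy-α-ionone; (3E)-4-[(1R,4R)-4-hydroxy-2,6,6-trimethylcyclohex-2-en-1-yl]but-3-en-2-one | O[C@H]1C=C(C)[C@H](/C=C/C(C)=O)C(C)(C)C1
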